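## Structural features

The target is a fully substituted furan-2(5H)-one (numbered O1, C2 lactone carbonyl, C3, C4, C5). C3 carries a free enol hydroxyl, C4 a 4-hydroxyphenyl group, and C5 both a methyl ester and a methylene bridge to C5' of a 2,3-dihydrobenzofuran (primed locants) that bears a 2-hydroxypropan-2-yl group at C2'. There are two stereocentres, the quaternary C5 and the secondary ether carbon C2', both S by CIP analysis of the drawn structure. They lie six bonds apart across an aromatic ring, so neither can direct the other and each needs its own reagent control. The fragile groups are the acidic, oxidisable 3-hydroxy enoate, the phenol, a methyl ester and a lactone on the same carbon (both open to base and nucleophiles), and a tertiary alcohol next to an aryl ether carbon that strong acid could dehydrate or ring-expand to a chroman. The real difficulty is C5, an oxygen-bearing quaternary centre with four different substituents and no neighbouring stereocentre. The C5–H of the corresponding des-alkyl butenolide is acidic (ester α-carbon and butenolide γ-position, with an aromatic 2-oxidofuran as anion), which makes a C5–CH2 disconnection attractive. In the dihydrofuran ring, C3' is an unsubstituted benzylic methylene bonded to the ether carbon C2' (O1'–C2'H–C3'H2–C3a'). That is the pattern left when a benzylic carbene inserts into a C–H bond of an aryl–O–CH2 group, and the key step uses it to form C3'–C2', close the five-membered ring and set C2'.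

## Logic of the disconnections

**17 ⇒ 15.** The two O–CH2Ph bonds and the O–Si bond are cut. The enol and phenol would consume base and electrophile in a C5 alkylation, and the tertiary hydroxyl would intercept a carbene. The gain is one protected intermediate from which all three masks fall in a single operation. The forward step must cleave two benzyl ethers without reducing the tetrasubstituted enol double bond or the allylic C5–O1 bond, and remove silicon with acid mild enough for the tertiary alcohol.

**15 ⇒ 9 + 14.** The C5–CH2 bond is cut. This is the most convergent cut: it gives two halves of similar size, each carrying one stereochemical problem, and it uses the acidity of C5–H in 14. The forward step must distinguish the faces of a planar furanolate by a chiral counter-cation, alkylate at C5 and not at C3 or oxygen, and use an electrophile reactive enough at low temperature.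

**14 ⇒ 13 ⇒ 10 + 11.** First the two benzyl ether C–O bonds are cut, then C4–C5 and O1–C2 of the ring. C5 is a carbinol carbon next to the benzylic carbon of an arylpyruvate, which is an aldol retron, and the lactone is the ester of that carbinol with the pyruvic carboxyl. The ring then comes from two commercial compounds in one flask. The cross-aldol must outrun pyruvate self-condensation, and O-benzylation must leave the acidic C5–H alone.

**9 ⇒ 8 ⇒ 7.** The C–Br bond and then the alcohol oxidation level are traced back to the ester. The electron-rich benzylic bromide is too labile to carry far, whereas the ester is an inert spectator with no activated C–H bonds in the carbene step. Reduction and bromination must leave the tertiary silyl ether and C2' untouched.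

**7 ⇒ 5 (through 6).** The C3'–C2' bond is cut. This removes the ring and the stereocentre together and leaves an achiral salicylaldehyde ether. The forward step must select one of two enantiotopic hydrogens, make intramolecular insertion faster than carbene dimerisation, and meet no free O–H.

**5 ⇒ 4 ⇒ 3 ⇒ 1 + 2.** The C=N bond, the O–Si bond and the aryl O–CH2 bond are cut in turn. The hydroxy-tert-butyl ether is the adduct of a phenoxide and a 1,1-disubstituted epoxide. The phenoxide must open the epoxide at its CH2 terminus, and hydrazine must condense with the aldehyde without attacking the ester or forming azine.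

## Other disconnections considered

**Alternative 1:** The cut runs through the benzene ring of the dihydrobenzofuran (C3a'–C7a', C4'–C5', C6'–C7'). It leaves the ynol-ether diyne A2, (S)-trimethyl({[2-methyl-2-(triethylsilyloxy)hex-5-yn-3-yl]oxy}ethynyl)silane, and the C5-propargyl butenolide A3. Forward, Cp*RuCl(cod) (divalent ruthenium) would couple the two tethered alkynes of A2 to a ruthenacyclopentadiene, insert the alkyne of A3 and eliminate the arene. This would give the 7'-silylated, fully protected target A1, and ipso-protodesilylation and deprotection would follow.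
- In favour: three C–C bonds and two rings form in the fragment-joining step; C2' comes from a preformed stereocentre and not from enantiotopic C–H discrimination; no diazo compound is handled. On convergence and on certainty at C2' this plan is the better one.
- Against: ynol ethers of secondary alcohols are laborious and thermally labile; the regiochemistry (C5' versus C6') rests on the steering effect of the silyl group; an extra desilylation is needed.
- Comparison: C5 must still be set by asymmetric alkylation of the same butenolide, now with a small propargyl halide, so on the hardest centre the two plans are equal. In step count the alternative is expected to be clearly longer, because A2 alone needs a multistep asymmetric synthesis.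

**Alternative 2:** The cut is O1–C5 of the lactone together with a former aromatic C–C bond. The precursor is the biaryl catechol A5, methyl 3-(benzyloxy)-2-[4-(benzyloxy)phenyl]-4,5-dihydroxybenzoate. Forward, peracetic acid would cleave the catechol between its hydroxylated carbons to the cis,cis-dienedioic acid A6. The carboxyl next to the benzyloxy carbon would then add in conjugate fashion to the ester-bearing alkene carbon to give the C5-carboxymethyl butenolide A4.
- In favour: the C3-oxygen, C4-aryl, C5-ester pattern is fixed by arene substitution (cross-coupling chemistry), so no ambident-enolate regiochemistry arises. On that point it is the better plan.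
- Against: the lactonisation creates C5 without any stereocontrol; two carboxyls and two alkenes allow other lactones; the peracid can attack the electron-rich aryl ether. A4 would then need a decarboxylative sp3–sp2 coupling to attach the dihydrobenzofuran, whose C2' centre would have to be made anyway.
- Comparison: mechanistically interesting, but weaker than the chosen plan on C5 control and longer overall.

**Alternative 3:** The cut is C3–C4 and O1–C5, with an isoxazoline as masked β-hydroxy-α-keto ester. Ethoxycarbonylformonitrile oxide A10, released from ethyl 2-chloro-2-(hydroxyimino)acetate A9, would add to the (E)-allylic alcohol A8 under Et2Zn (divalent zinc) and a diisopropyl tartrate to give isoxazoline A7.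
- In favour: the quaternary C5 is set by an established hydroxyl-directed asymmetric cycloaddition type, and the concerted mechanism transfers alkene geometry. On precedent for the C5-forming event it is better than the chosen plan, whose alkylation is new for this anion.
- Against: a trisubstituted, aryl-conjugated alkene is a sluggish dipolarophile, and nitrile oxide dimerisation competes. The endgame needs N–O cleavage, lactonisation and oxidation of CH2OH to the methyl ester in the presence of the enol. A8 also contains the dihydrobenzofuran, so C2' still has to be made separately.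
- Comparison: equal on the C2' problem, better on C5 precedent, worse on step economy and redox economy.

Key step: step 4

Assumption: the sense of induction of Rh2(PTAD)4 in step 4 and of the (11bS)-ammonium salt in step 9 cannot be assigned in advance for these substrates; in step 4 the catalyst antipode that leads to 2'S is identified by a trial run. In step 9 the antipode written is taken to give 5S, and the mirror-image catalyst would be used if a trial run pointed the other way.

## Route

Step 1
Reactants: 1 methyl 3-formyl-4-hydroxybenzoate; 2 2,2-dimethyloxirane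
Product: 3 methyl 3-formyl-4-(2-hydroxy-2-methylpropoxy)benzoate
Conditions: K2CO3 (0.3 equiv), 2 (3 equiv), DMF, 90 °C, sealed tube
Reagents that add atoms: none
Why: Base-mediated epoxide opening (Williamson-type etherification): the phenoxide attacks the unsubstituted CH2 terminus of the 1,1-disubstituted epoxide by SN2, which unveils the tertiary alcohol directly; the non-enolisable aldehyde and the ester are spectators under carbonate.

Step 2
Reactants: 3 methyl 3-formyl-4-(2-hydroxy-2-methylpropoxy)benzoate
Product: 4 methyl 3-formyl-4-[2-methyl-2-(triethylsilyloxy)propoxy]benzoate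
Conditions: TESOTf, 2,6-lutidine, CH2Cl2, 0 °C
Reagents that add atoms: triethylsilyl trifluoromethanesulfonate, CC[Si](CC)(CC)OS(=O)(=O)C(F)(F)F
Why: Silylation of a hindered tertiary alcohol needs the silyl triflate with a non-nucleophilic base; the triethylsilyl group removes the O–H insertion competitor of step 4 and is later lost in mild acid.

Step 3
Reactants: 4 methyl 3-formyl-4-[2-methyl-2-(triethylsilyloxy)propoxy]benzoate
Product: 5 methyl 3-[(E)-hydrazonomethyl]-4-[2-methyl-2-(triethylsilyloxy)propoxy]benzoate
Conditions: N2H4·H2O (6 equiv), EtOH, 0 °C, 1 h; extractive work-up, used at once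
Reagents that add atoms: hydrazine hydrate, NN.O
Why: Hydrazone formation: condensation of the aryl aldehyde with excess hydrazine is fast at 0 °C, whereas hydrazinolysis of the deactivated methyl benzoate needs heat; the excess suppresses azine formation and the crude hydrazone is not stored.

Step 4
Reactants: 5 methyl 3-[(E)-hydrazonomethyl]-4-[2-methyl-2-(triethylsilyloxy)propoxy]benzoate
Product: 7 methyl (S)-2-[2-(triethylsilyloxy)propan-2-yl]-2,3-dihydrobenzofuran-5-carboxylate, via aryldiazomethane 6 (not isolated)
Conditions: MnO2 (8 equiv), CH2Cl2, 0 °C, dark; cold filtration; filtrate added over 3 h to Rh2(PTAD)4 (1 mol%, the antipode that furnishes the 2'S product), CH2Cl2, −20 → 0 °C, high dilution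
Reagents that add atoms: none
Why: MnO2 dehydrogenates the N–H hydrazone to the aryldiazomethane 6, which is kept cold in solution, never concentrated, and fed slowly to the catalyst. Rh2(PTAD)4, the dirhodium tetrakis[(1-adamantyl)(N-phthalimido)acetate] complex of divalent rhodium, expels N2 to give an electrophilic donor-type rhodium carbene, which inserts through a concerted, asynchronous, hydride-transfer-like three-centre transition state into a C–H bond of the O–CH2 group. The closest known reaction type is the dirhodium-catalysed enantioselective intramolecular C–H insertion of hydrazone-derived donor carbenes into ether α-C–H bonds to give 2,3-dihydrobenzofurans; the aryl/hydrogen carbene and the β-quaternary methylene extend it. The dihydrofuran closes in the 1,5 mode: the carbene carbon (C3') and the C–H carbon (C2') are linked through C3a', C7a' and O1', so the new C3'–C2' bond completes a five-membered ring, and the methyl or silyl C–H bonds would need seven-membered or larger transition states. C2' is set by the catalyst: the chiral carboxylate bowl should allow the bulky C(CH3)2OSiEt3 group to point out of the pocket in one orientation only, so that with the chosen antipode the pro-S hydrogen is replaced with retention to give the 2'S product. The step needs site selectivity, selection of one enantiotopic hydrogen, and insertion faster than carbene dimerisation to azine or stilbene. The ether oxygen activates the targeted C–H bonds, the gem-dimethyl group holds the chain near the carbene, the silyl ether removes the O–H competitor, and slow addition at high dilution keeps the diazo concentration low.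

Step 5
Reactants: 7 methyl (S)-2-[2-(triethylsilyloxy)propan-2-yl]-2,3-dihydrobenzofuran-5-carboxylate
Product: 8 {(S)-2-[2-(triethylsilyloxy)propan-2-yl]-2,3-dihydrobenzofuran-5-yl}methanol
Conditions: i-Bu2AlH (2.5 equiv), CH2Cl2, −78 → 0 °C; aq. KNaC4H4O6 work-up
Reagents that add atoms: none
Why: Hydride reduction of the aryl ester to the benzylic alcohol; the tertiary silyl ether, the aryl ether and C2' are inert to i-Bu2AlH at low temperature.

Step 6
Reactants: 8 {(S)-2-[2-(triethylsilyloxy)propan-2-yl]-2,3-dihydrobenzofuran-5-yl}methanol
Product: 9 (S)-5-(bromomethyl)-2-[2-(triethylsilyloxy)propan-2-yl]-2,3-dihydrobenzofuran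
Conditions: CBr4, PPh3, 2,6-lutidine (0.2 equiv), CH2Cl2, 0 °C; short silica plug, used at once
Reagents that add atoms: carbon tetrabromide, BrC(Br)(Br)Br
Why: Appel bromination: bromide displaces the alkoxyphosphonium group under near-neutral conditions that leave the tertiary silyl ether intact; the electron-rich benzylic bromide is not stored.

Step 7
Reactants: 10 4-hydroxyphenylpyruvic acid; 11 methyl glyoxylate
Product: 13 methyl 3-hydroxy-4-(4-hydroxyphenyl)-2-oxo-2,5-dihydrofuran-5-carboxylate (racemic), via aldol adduct 12 (not isolated)
Conditions: 11 (1.5 equiv, freshly depolymerised), Et3N (2.2 equiv), THF, 0 °C → rt; then 2 M aq. HCl, rt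
Reagents that add atoms: none
Why: Cross-aldol addition then lactonisation: the arylpyruvate enolate adds through its benzylic carbon to the highly electrophilic aldehyde of 11 (forming C4–C5); on acidification the γ-hydroxy α-keto acid closes to the five-membered lactone and enolises to the conjugated 3-hydroxybutenolide. C5 forms racemic, which does not matter because it is planarised in step 9.

Step 8
Reactants: 13 methyl 3-hydroxy-4-(4-hydroxyphenyl)-2-oxo-2,5-dihydrofuran-5-carboxylate
Product: 14 methyl 3-(benzyloxy)-4-[4-(benzyloxy)phenyl]-2-oxo-2,5-dihydrofuran-5-carboxylate (racemic)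
Conditions: BnOH (2.2 equiv), PPh3 (2.4 equiv), DIAD (2.4 equiv), THF, 0 °C → rt
Reagents that add atoms: benzyl alcohol, OCc1ccccc1
Why: Mitsunobu etherification: both acidic hydroxyls (enol and phenol) are O-benzylated under neutral redox conditions, which avoids carbonate/benzyl halide conditions under which the acidic C5–H could be C-alkylated.

Step 9
Reactants: 14 methyl 3-(benzyloxy)-4-[4-(benzyloxy)phenyl]-2-oxo-2,5-dihydrofuran-5-carboxylate; 9 (S)-5-(bromomethyl)-2-[2-(triethylsilyloxy)propan-2-yl]-2,3-dihydrobenzofuran
Product: 15 methyl (5S)-3-(benzyloxy)-4-[4-(benzyloxy)phenyl]-2-oxo-5-({(2S)-2-[2-(triethylsilyloxy)propan-2-yl]-2,3-dihydrobenzofuran-5-yl}methyl)-2,5-dihydrofuran-5-carboxylate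
Conditions: 9 (1.3 equiv), (11bS)-4,4-dibutyl-2,6-bis(3,4,5-trifluorophenyl)-4,5-dihydro-3H-dinaphtho[2,1-c:1',2'-e]azepinium bromide (5 mol%), Cs2CO3 (solid, 2 equiv), toluene, −20 °C
Reagents that add atoms: none
Why: Proposed new method: solid Cs2CO3 deprotonates C5–H of 14 at the interface (ester α-carbon and butenolide γ-position, giving an aromatic 2-oxidofuran); the anion is extracted as a tight ion pair with the C2-symmetric chiral ammonium cation, which shields one face of the planar anion so that C5 attacks the benzylic bromide 9 from the open face and the quaternary centre is set under catalyst control, the remote C2' centre of 9 not being expected to interfere; C5 should be preferred over C3 and oxygen because it is the ester α-carbon and its alkylation keeps the conjugated enol-ether lactone; the closest known reaction type is the enantioselective phase-transfer benzylation of cyclic α-substituted β-keto esters, α-acyloxy malonates and 3-substituted oxindoles to quaternary centres with binaphthyl-derived ammonium salts.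

Step 10
Reactants: 15 methyl (5S)-3-(benzyloxy)-4-[4-(benzyloxy)phenyl]-2-oxo-5-({(2S)-2-[2-(triethylsilyloxy)propan-2-yl]-2,3-dihydrobenzofuran-5-yl}methyl)-2,5-dihydrofuran-5-carboxylate
Product: 17 methyl (5S)-3-hydroxy-4-(4-hydroxyphenyl)-5-{[(2S)-2-(2-hydroxypropan-2-yl)-2,3-dihydrobenzofuran-5-yl]methyl}-2-oxo-2,5-dihydrofuran-5-carboxylate, via triethylsilyl ether 16 (not isolated)
Conditions: H2 (1 atm), Pd/C (10 wt%), MeOH, rt; then 1 M aq. HCl (cat.), rt
Reagents that add atoms: none
Why: Hydrogenolysis of the benzyl enol ether and the benzyl aryl ether over Pd/C, then acid-catalysed cleavage of the tertiary triethylsilyl ether in the same flask; the tetrasubstituted enol double bond, the quaternary allylic C5–O1 bond and both stereocentres should be untouched, and methanol as solvent makes ester exchange degenerate.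

## Compound list

1 | methyl 3-formyl-4-hydroxybenzoate | COC(=O)c1ccc(O)c(C=O)c1 | starting material
2 | 2,2-dimethyloxirane | CC1(C)CO1 | starting material
3 | methyl 3-formyl-4-(2-hydroxy-2-methylpropoxy)benzoate | COC(=O)c1ccc(OCC(C)(C)O)c(C=O)c1 | intermediate
4 | methyl 3-formyl-4-[2-methyl-2-(triethylsilyloxy)propoxy]benzoate | COC(=O)c1ccc(OCC(C)(C)O[Si](CC)(CC)CC)c(C=O)c1 | intermediate
5 | methyl 3-[(E)-hydrazonomethyl]-4-[2-methyl-2-(triethylsilyloxy)propoxy]benzoate | COC(=O)c1ccc(OCC(C)(C)O[Si](CC)(CC)CC)c(/C=N/N)c1 | intermediate
6 | methyl 3-(diazomethyl)-4-[2-methyl-2-(triethylsilyloxy)propoxy]benzoate | COC(=O)c1ccc(OCC(C)(C)O[Si](CC)(CC)CC)c(C=[N+]=[N-])c1 | intermediate (not isolated)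
7 | methyl (S)-2-[2-(triethylsilyloxy)propan-2-yl]-2,3-dihydrobenzofuran-5-carboxylate | COC(=O)c1ccc2c(c1)C[C@@H](C(C)(C)O[Si](CC)(CC)CC)O2 | intermediate
8 | {(S)-2-[2-(triethylsilyloxy)propan-2-yl]-2,3-dihydrobenzofuran-5-yl}methanol | OCc1ccc2c(c1)C[C@@H](C(C)(C)O[Si](CC)(CC)CC)O2 | intermediate
9 | (S)-5-(bromomethyl)-2-[2-(triethylsilyloxy)propan-2-yl]-2,3-dihydrobenzofuran | BrCc1ccc2c(c1)C[C@@H](C(C)(C)O[Si](CC)(CC)CC)O2 | intermediate
10 | 4-hydroxyphenylpyruvic acid | O=C(O)C(=O)Cc1ccc(O)cc1 | starting material
11 | methyl glyoxylate | COC(=O)C=O | starting material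
12 | 4-hydroxy-3-(4-hydroxyphenyl)-5-methoxy-2,5-dioxopentanoic acid (diastereomer mixture) | COC(=O)C(O)C(c1ccc(O)cc1)C(=O)C(=O)O | intermediate (not isolated)
13 | methyl 3-hydroxy-4-(4-hydroxyphenyl)-2-oxo-2,5-dihydrofuran-5-carboxylate (racemic) | COC(=O)C1OC(=O)C(O)=C1c1ccc(O)cc1 | intermediate
14 | methyl 3-(benzyloxy)-4-[4-(benzyloxy)phenyl]-2-oxo-2,5-dihydrofuran-5-carboxylate (racemic) | COC(=O)C1OC(=O)C(OCc2ccccc2)=C1c1ccc(OCc2ccccc2)cc1 | intermediate
15 | methyl (5S)-3-(benzyloxy)-4-[4-(benzyloxy)phenyl]-2-oxo-5-({(2S)-2-[2-(triethylsilyloxy)propan-2-yl]-2,3-dihydrobenzofuran-5-yl}methyl)-2,5-dihydrofuran-5-carboxylate | COC(=O)[C@@]1(Cc2ccc3c(c2)C[C@@H](C(C)(C)O[Si](CC)(CC)CC)O3)OC(=O)C(OCc2ccccc2)=C1c1ccc(OCc2ccccc2)cc1 | intermediate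
16 | methyl (5S)-3-hydroxy-4-(4-hydroxyphenyl)-2-oxo-5-({(2S)-2-[2-(triethylsilyloxy)propan-2-yl]-2,3-dihydrobenzofuran-5-yl}methyl)-2,5-dihydrofuran-5-carboxylate | COC(=O)[C@@]1(Cc2ccc3c(c2)C[C@@H](C(C)(C)O[Si](CC)(CC)CC)O3)OC(=O)C(O)=C1c1ccc(O)cc1 | intermediate (not isolated)
17 | methyl (5S)-3-hydroxy-4-(4-hydroxyphenyl)-5-{[(2S)-2-(2-hydroxypropan-2-yl)-2,3-dihydrobenzofuran-5-yl]methyl}-2-oxo-2,5-dihydrofuran-5-carboxylate | COC(=O)[C@@]1(Cc2ccc3c(c2)C[C@@H](C(C)(C)O)O3)OC(=O)C(O)=C1c1ccc(O)cc1 | target

## Step count and least certain steps

Total: 10 steps. Longest linear sequence: 8 steps (steps 1–6, 9, 10). The butenolide branch (steps 7 and 8) joins at step 9.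

**Step 9 (proposed new method).** The most likely failures are insufficient facial discrimination in the ion pair of an anion class not yet tried with such catalysts, competing alkylation at C3 or oxygen of the ambident furanolate, uncatalysed background alkylation, and solvolysis of the labile bromide. The fallback uses known chemistry and gives up catalyst control. Setting out from 14 and 9, a plain base-mediated ester-enolate benzylation (Cs2CO3, MeCN, 0 °C, no chiral salt) would give 15 together with its C5 epimer, methyl (5R)-3-(benzyloxy)-4-[4-(benzyloxy)phenyl]-2-oxo-5-({(2S)-2-[2-(triethylsilyloxy)propan-2-yl]-2,3-dihydrobenzofuran-5-yl}methyl)-2,5-dihydrofuran-5-carboxylate F1. Because C2' is already fixed, the two are diastereomers and can be separated by ordinary preparative chromatography. The route is rejoined at 15.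

**Step 4 (key step).** Carbene dimerisation (azine or stilbene formation) may outrun insertion into a hindered, neopentyl-type C–H bond whose ether oxygen is made less donating by the para ester. A carbene whose second substituent is only hydrogen may discriminate poorly between the enantiotopic hydrogens. The unstabilised diazo compound may also decompose before it reaches the catalyst. The fallback forms the ring by classical condensation and sets C2' by hydrogenation. Setting out from 1:
- Rap–Stoermer condensation with chloroacetone (K2CO3, acetone, reflux) would give methyl 2-acetylbenzofuran-5-carboxylate F2.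
- Chemoselective addition of MeMgBr (1.1 equiv, THF, −78 °C) to the ketone would give methyl 2-(2-hydroxypropan-2-yl)benzofuran-5-carboxylate F3.
- TESOTf/2,6-lutidine would give methyl 2-[2-(triethylsilyloxy)propan-2-yl]benzofuran-5-carboxylate F4.
- Enantioselective hydrogenation of the furan C2'=C3' bond would give 7. The catalyst would be Ru(cod)(2-methylallyl)2 with the carbene ligand from 1,3-bis[(R)-1-(naphthalen-1-yl)ethyl]-4,5-dihydroimidazolium tetrafluoroborate and KOt-Bu, under H2 pressure, with the ligand antipode chosen to give 2'S.

The route is rejoined at 7.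

**Step 3.** The N-unsubstituted aldehyde hydrazone may disproportionate to the azine on concentration, and excess hydrazine may slowly attack the methyl ester. The fallback changes the diazo precursor and the way the diazo group is released. Setting out from 4, condensation with 4-methylbenzenesulfonohydrazide (MeOH, rt) would give the stable, crystalline methyl 3-{(E)-[2-(4-methylphenylsulfonyl)hydrazinylidene]methyl}-4-[2-methyl-2-(triethylsilyloxy)propoxy]benzoate F5. Its sodium salt (NaH, then BnEt3NCl, 40 °C) would release 6 slowly by Bamford–Stevens fragmentation in the presence of the rhodium catalyst. The route is rejoined at 6 and continues to 7.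

**Step 7.** Self-condensation of the arylpyruvic acid, incomplete depolymerisation of the glyoxylate, reversal of the aldol, or ester hydrolysis during acidification may lower throughput. The fallback replaces the direct base-mediated aldol by a preformed nucleophile under Lewis acid. Setting out from 10:
- Fischer esterification (MeOH, cat. H2SO4) would give methyl 3-(4-hydroxyphenyl)-2-oxopropanoate F6.
- TMSCl/Et3N would give methyl (Z)-2-(trimethylsilyloxy)-3-[4-(trimethylsilyloxy)phenyl]acrylate F7.
- Mukaiyama aldol addition to 11 (BF3·OEt2, CH2Cl2, −78 °C, acidic work-up) would give dimethyl 2-hydroxy-3-(4-hydroxyphenyl)-4-oxopentanedioate F8.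
- TsOH in warm toluene would lactonise F8 with loss of methanol.

The route is rejoined at 13.

## Further compounds

F1 | step 9 | methyl (5R)-3-(benzyloxy)-4-[4-(benzyloxy)phenyl]-2-oxo-5-({(2S)-2-[2-(triethylsilyloxy)propan-2-yl]-2,3-dihydrobenzofuran-5-yl}methyl)-2,5-dihydrofuran-5-carboxylate | COC(=O)[C@]1(Cc2ccc3c(c2)C[C@@H](C(C)(C)O[Si](CC)(CC)CC)O3)OC(=O)C(OCc2ccccc2)=C1c1ccc(OCc2ccccc2)cc1
F2 | step 4 | methyl 2-acetylbenzofuran-5-carboxylate | COC(=O)c1ccc2oc(C(C)=O)cc2c1
F3 | step 4 | methyl 2-(2-hydroxypropan-2-yl)benzofuran-5-carboxylate | COC(=O)c1ccc2oc(C(C)(C)O)cc2c1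
F4 | step 4 | methyl 2-[2-(triethylsilyloxy)propan-2-yl]benzofuran-5-carboxylate | COC(=O)c1ccc2oc(C(C)(C)O[Si](CC)(CC)CC)cc2c1
F5 | step 3 | methyl 3-{(E)-[2-(4-methylphenylsulfonyl)hydrazinylidene]methyl}-4-[2-methyl-2-(triethylsilyloxy)propoxy]benzoate | COC(=O)c1ccc(OCC(C)(C)O[Si](CC)(CC)CC)c(/C=N/NS(=O)(=O)c2ccc(C)cc2)c1
F6 | step 7 | methyl 3-(4-hydroxyphenyl)-2-oxopropanoate | COC(=O)C(=O)Cc1ccc(O)cc1
F7 | step 7 | methyl (Z)-2-(trimethylsilyloxy)-3-[4-(trimethylsilyloxy)phenyl]acrylate | COC(=O)/C(O[Si](C)(C)C)=C/c1ccc(O[Si](C)(C)C)cc1
F8 | step 7 | dimethyl 2-hydroxy-3-(4-hydroxyphenyl)-4-oxopentanedioate (diastereomer mixture) | COC(=O)C(O)C(c1ccc(O)cc1)C(=O)C(=O)OC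
A1 | alternative 1 | methyl (5S)-3-(benzyloxy)-4-[4-(benzyloxy)phenyl]-2-oxo-5-({(2S)-2-[2-(triethylsilyloxy)propan-2-yl]-7-(trimethylsilyl)-2,3-dihydrobenzofuran-5-yl}methyl)-2,5-dihydrofuran-5-carboxylate | COC(=O)[C@@]1(Cc2cc([Si](C)(C)C)c3c(c2)C[C@@H](C(C)(C)O[Si](CC)(CC)CC)O3)OC(=O)C(OCc2ccccc2)=C1c1ccc(OCc2ccccc2)cc1
A2 | alternative 1 | (S)-trimethyl({[2-methyl-2-(triethylsilyloxy)hex-5-yn-3-yl]oxy}ethynyl)silane | C#CC[C@@H](C(C)(C)O[Si](CC)(CC)CC)OC#C[Si](C)(C)C
A3 | alternative 1 | methyl (5S)-3-(benzyloxy)-4-[4-(benzyloxy)phenyl]-2-oxo-5-(prop-2-yn-1-yl)-2,5-dihydrofuran-5-carboxylate | COC(=O)[C@@]1(CC#C)OC(=O)C(OCc2ccccc2)=C1c1ccc(OCc2ccccc2)cc1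
A4 | alternative 2 | {(5S)-3-(benzyloxy)-4-[4-(benzyloxy)phenyl]-5-(methoxycarbonyl)-2-oxo-2,5-dihydrofuran-5-yl}acetic acid | COC(=O)[C@@]1(CC(=O)O)OC(=O)C(OCc2ccccc2)=C1c1ccc(OCc2ccccc2)cc1
A5 | alternative 2 | methyl 3-(benzyloxy)-2-[4-(benzyloxy)phenyl]-4,5-dihydroxybenzoate | COC(=O)c1cc(O)c(O)c(OCc2ccccc2)c1-c1ccc(OCc2ccccc2)cc1
A6 | alternative 2 | cis,cis-2-(benzyloxy)-3-[4-(benzyloxy)phenyl]-4-(methoxycarbonyl)hexa-2,4-dienedioic acid | OC(=O)/C(OCc1ccccc1)=C(c1ccc(OCc2ccccc2)cc1)\C(C(=O)OC)=C/C(=O)O
A7 | alternative 3 | ethyl (4S,5S)-4-[4-(benzyloxy)phenyl]-5-(hydroxymethyl)-5-({(2S)-2-[2-(triethylsilyloxy)propan-2-yl]-2,3-dihydrobenzofuran-5-yl}methyl)-4,5-dihydroisoxazole-3-carboxylate | OC[C@@]1(Cc2ccc3c(c2)C[C@@H](C(C)(C)O[Si](CC)(CC)CC)O3)ON=C(C(=O)OCC)[C@@H]1c1ccc(OCc2ccccc2)cc1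
A8 | alternative 3 | (E)-3-[4-(benzyloxy)phenyl]-2-({(2S)-2-[2-(triethylsilyloxy)propan-2-yl]-2,3-dihydrobenzofuran-5-yl}methyl)prop-2-en-1-ol | OC/C(Cc1ccc2c(c1)C[C@@H](C(C)(C)O[Si](CC)(CC)CC)O2)=C/c1ccc(OCc2ccccc2)cc1
A9 | alternative 3 | ethyl 2-chloro-2-(hydroxyimino)acetate | CCOC(=O)C(Cl)=NO
A10 | alternative 3 | ethoxycarbonylformonitrile oxide | CCOC(=O)C#[N+][O-]
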